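A direct plan would acetylate 3,4,5-trimethoxyphenol A1, add the fourth ring-A methoxy group by bromination and CuBr-catalysed methoxylation with NaOMe to reach 1-(2-hydroxy-3,4,5,6-tetramethoxyphenyl)ethanone A2, condense ketone A2 with 4-(benzyloxy)-3,5-dimethoxybenzaldehyde A3 to the chalcone A4, close ring C oxidatively with I2/DMSO to the benzyl-protected hexaalkoxyflavone A5, debenzylate to the 4'-phenol A6 and finally cleave the 5-OMe group with BCl3.
Its weakest steps would be:
- The final 5-O-demethylation of A6: O5 would be methylated early only to be unmasked at the end, and the choice of one methoxy group out of six would rest on chelation alone, on the most valuable intermediate.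
- The bromination/methoxylation pair between A1 and A2: two steps, one of them a CuBr-catalysed coupling on a base-sensitive hydroxyacetophenone, would add a single OMe, so a simple acetophenone would need a long linear run-up.
- The aldol condensation of the doubly ortho-substituted ketone A2 with aldehyde A3 and the separate oxidation of chalcone A4: the hindered ketone would need days in strong base, and the flavone oxidation level would be reached only in a further hot oxidative step.

**Retrosynthetic overview**
- Ring A carries four contiguous oxygens on C5–C8, with O5 and O8 para and O6 and O7 vicinal. This is the pattern of a squarate, so C5, C6, C7, C8 and all four of their oxygens are taken from dimethyl squarate.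
- C8a and C4a are C6 and C5 of a preformed 2-aryl-4H-pyran-4-one. The C8–C8a bond is made by adding the C6-lithiated pyranone to the squarate, and the C4a–C5 bond by the thermal ring expansion of the resulting cyclobutenone.
- Ring order: ring B is bought, ring C is closed from an acid chloride and a methoxyenone, and ring A is built last, from a four-membered ring.
- The ketene oxygen emerges as the free, chelated 5-OH and the carbinol oxygen, methylated at the cyclobutenone stage, as 8-OMe. No late demethylation, no ring-A methoxylation sequence, no chalcone and no oxidation step are needed.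

Key step: step 4

Assumption: 4-(benzyloxy)-3,5-dimethoxybenzoic acid, (E)-4-methoxybut-3-en-2-one and dimethyl squarate are bought as catalogue compounds; the single stereocentre that appears on the way (in the cyclobutenone) is racemic and is erased by the key step.

Step 1
Reactants: 1 4-(benzyloxy)-3,5-dimethoxybenzoic acid
Product: 2 4-(benzyloxy)-3,5-dimethoxybenzoyl chloride
Conditions: (COCl)2 (1.3 equiv), DMF (cat.), CH2Cl2, 0 °C to rt, 2 h; evaporate
Reagents that add atoms: oxalyl chloride, O=C(Cl)C(=O)Cl
Why: Acid chloride formation through chloroiminium (Vilsmeier-type) activation of the carboxylic acid is routine and should leave the benzyl and methyl aryl ethers untouched.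

Step 2
Reactants: 2 4-(benzyloxy)-3,5-dimethoxybenzoyl chloride; 3 (E)-4-methoxybut-3-en-2-one (2.1 equiv)
Product: 5 2-[4-(benzyloxy)-3,5-dimethoxyphenyl]-4H-pyran-4-one, via methoxyenedione 4 (not isolated)
Conditions: 3, LiN(SiMe3)2 (2.1 equiv), THF, −78 °C, 30 min; 2 (1 equiv), −78 °C, 1 h; aq. NH4Cl; crude in toluene, CF3CO2H (0.2 equiv), rt, 12 h
Reagents that add atoms: none
Why: Claisen-type C-acylation of the kinetic methyl-side lithium enolate (the second equivalent of enolate takes up the acidic proton of the 1,3-diketone) should be followed by acid-catalysed 6-endo oxa-Michael addition of the enol oxygen and loss of methanol, the standard γ-pyrone synthesis from a β-methoxyenone.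

Step 3
Reactants: 5 2-[4-(benzyloxy)-3,5-dimethoxyphenyl]-4H-pyran-4-one; 6 dimethyl squarate (3,4-dimethoxycyclobut-3-ene-1,2-dione) (1.3 equiv)
Product: 9 racemic 2-[4-(benzyloxy)-3,5-dimethoxyphenyl]-6-(1,2,3-trimethoxy-4-oxocyclobut-2-en-1-yl)-4H-pyran-4-one, via 6-lithiopyranone 7 (not isolated), via lithium alkoxide 8 (not isolated)
Conditions: lithium 2,2,6,6-tetramethylpiperidide (1.1 equiv, from 2,2,6,6-tetramethylpiperidine and n-BuLi), THF, −78 °C, 15 min; 6 in THF (precooled, one portion), −78 °C, 30 min; MeOTf (1.5 equiv), −78 to −20 °C; aq. NaHCO3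
Reagents that add atoms: methyl trifluoromethanesulfonate, COS(=O)(=O)C(F)(F)F
Why: Kinetic vinylic deprotonation should take place at C6–H next to the ring oxygen (the position lithiated in chromones, N-alkyl-4-quinolones and uracils), followed by 1,2-addition of the vinyllithium to one of the two equivalent squarate carbonyl groups and O-methylation of the tertiary lithium alkoxide; the new quaternary stereocentre is formed racemic and is destroyed in step 4.

Step 4
Reactants: 9 racemic 2-[4-(benzyloxy)-3,5-dimethoxyphenyl]-6-(1,2,3-trimethoxy-4-oxocyclobut-2-en-1-yl)-4H-pyran-4-one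
Product: 12 2-[4-(benzyloxy)-3,5-dimethoxyphenyl]-5-hydroxy-6,7,8-trimethoxy-4H-chromen-4-one, via dienylketene 10 (not isolated), via cyclohexadienone 11 (not isolated)
Conditions: p-xylene (0.01 M, degassed), 138 °C, 2 h, Ar
Reagents that add atoms: none
Why: Heating should open the cyclobutenone by a conrotatory 4π electrocyclic cleavage of the C1–C4 bond, in which the methoxy donor on C4 rotates outward and so places the pyranonyl group inward, cis to the new ketene (dienylketene 10). A disrotatory 6π electrocyclization of 10 then joins the ketene carbon to C5 of the pyranone, which closes the six-membered carbocyclic ring A onto the finished rings B and C and forms the C4a–C5 bond of the flavone (cyclohexadienone 11). Enolization of 11, whose C4a–H lies between two carbonyl groups, gives the aromatic ring, so that the ketene oxygen appears as the free 5-OH hydrogen-bonded to the C4 carbonyl and the methylated carbinol oxygen as 8-OMe. The closest known reaction type is the thermal ring expansion (Moore rearrangement) of 4-alkenyl- and 4-heteroaryl-4-alkoxycyclobutenones to hydroquinone monoethers and annulated phenols. No stereocentre is formed and the one of 9 is destroyed. The step needs only regiochemical fidelity, which the substrate secures because the pyranone carbon that bears the cyclobutenone has a single carbon neighbour (C5–H; the other neighbour is the ring oxygen), and high dilution under argon should keep the ketene from intermolecular reactions.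

Step 5
Reactants: 12 2-[4-(benzyloxy)-3,5-dimethoxyphenyl]-5-hydroxy-6,7,8-trimethoxy-4H-chromen-4-one
Product: 13 5,4'-dihydroxy-6,7,8,3',5'-pentamethoxyflavone (5-hydroxy-2-(4-hydroxy-3,5-dimethoxyphenyl)-6,7,8-trimethoxy-4H-chromen-4-one)
Conditions: H2 (1 atm), palladium on carbon (10 wt % Pd, 5 mol % Pd), EtOAc/MeOH 1:1, rt, 2 h
Reagents that add atoms: none
Why: Catalytic hydrogenolysis of the benzylic C–O bond is fast at 1 atm and room temperature, conditions under which the flavone C2=C3 bond, the carbonyl group and the aryl methyl ethers should not be reduced.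

**Compound list**
1 | 4-(benzyloxy)-3,5-dimethoxybenzoic acid | COc1cc(C(=O)O)cc(OC)c1OCc1ccccc1 | starting material
2 | 4-(benzyloxy)-3,5-dimethoxybenzoyl chloride | COc1cc(C(=O)Cl)cc(OC)c1OCc1ccccc1 | intermediate
3 | (E)-4-methoxybut-3-en-2-one | CO/C=C/C(C)=O | starting material
4 | (E)-1-[4-(benzyloxy)-3,5-dimethoxyphenyl]-5-methoxypent-4-ene-1,3-dione (methoxyenedione, present largely as its enol; not isolated) | CO/C=C/C(=O)CC(=O)c1cc(OC)c(OCc2ccccc2)c(OC)c1 | intermediate
5 | 2-[4-(benzyloxy)-3,5-dimethoxyphenyl]-4H-pyran-4-one | COc1cc(-c2cc(=O)cco2)cc(OC)c1OCc1ccccc1 | intermediate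
6 | dimethyl squarate (3,4-dimethoxycyclobut-3-ene-1,2-dione) | COC1=C(OC)C(=O)C1=O | starting material
7 | 2-[4-(benzyloxy)-3,5-dimethoxyphenyl]-6-lithio-4H-pyran-4-one (not isolated) | COc1cc(-c2cc(=O)cc([Li])o2)cc(OC)c1OCc1ccccc1 | intermediate
8 | lithium alkoxide of racemic 2-[4-(benzyloxy)-3,5-dimethoxyphenyl]-6-(1-hydroxy-2,3-dimethoxy-4-oxocyclobut-2-en-1-yl)-4H-pyran-4-one (not isolated) | COC1=C(OC)C([O-])(c2cc(=O)cc(-c3cc(OC)c(OCc4ccccc4)c(OC)c3)o2)C1=O.[Li+] | intermediate
9 | racemic 2-[4-(benzyloxy)-3,5-dimethoxyphenyl]-6-(1,2,3-trimethoxy-4-oxocyclobut-2-en-1-yl)-4H-pyran-4-one | COC1=C(OC)C(OC)(c2cc(=O)cc(-c3cc(OC)c(OCc4ccccc4)c(OC)c3)o2)C1=O | intermediate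
10 | (Z)-4-{6-[4-(benzyloxy)-3,5-dimethoxyphenyl]-4-oxo-4H-pyran-2-yl}-2,3,4-trimethoxybuta-1,3-dien-1-one (dienylketene; not isolated) | O=C=C(OC)/C(OC)=C(/OC)c1cc(=O)cc(-c2cc(OC)c(OCc3ccccc3)c(OC)c2)o1 | intermediate
11 | racemic 2-[4-(benzyloxy)-3,5-dimethoxyphenyl]-6,7,8-trimethoxy-4H-chromene-4,5(4aH)-dione (cyclohexadienone; not isolated) | O=C1C(OC)=C(OC)C(OC)=C2OC(-c3cc(OC)c(OCc4ccccc4)c(OC)c3)=CC(=O)C12 | intermediate
12 | 2-[4-(benzyloxy)-3,5-dimethoxyphenyl]-5-hydroxy-6,7,8-trimethoxy-4H-chromen-4-one | COc1cc(-c2cc(=O)c3c(O)c(OC)c(OC)c(OC)c3o2)cc(OC)c1OCc1ccccc1 | intermediate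
13 | 5,4'-dihydroxy-6,7,8,3',5'-pentamethoxyflavone (5-hydroxy-2-(4-hydroxy-3,5-dimethoxyphenyl)-6,7,8-trimethoxy-4H-chromen-4-one; achiral) | COc1cc(-c2cc(=O)c3c(O)c(OC)c(OC)c(OC)c3o2)cc(OC)c1O | target

Total step count: 5. Longest linear sequence: 5 steps (1 to 13).

**Steps most likely to fail**

Step 3. The 6-lithio species may fragment by α-elimination of the ring oxygen (ring opening to an acetylenic diketonate), or form in competition with deprotonation at C3 or C5, before it meets the squarate. Methyl triflate may also attack the pyranone carbonyl oxygen. The fallback sets out from 5 and comes back at 9. Pyranone 5 would be zincated next to the ring oxygen with (2,2,6,6-tetramethylpiperidin-1-yl)zinc chloride–lithium chloride (TMPZnCl·LiCl; THF, 25 °C) and quenched with I2 to give 2-[4-(benzyloxy)-3,5-dimethoxyphenyl]-6-iodo-4H-pyran-4-one F1. Iodine–magnesium exchange (i-PrMgCl·LiCl, THF, −78 °C) would give the more covalent and more persistent 6-magnesio species, which would add to squarate 6 and give, after aq. NH4Cl, racemic 2-[4-(benzyloxy)-3,5-dimethoxyphenyl]-6-(1-hydroxy-2,3-dimethoxy-4-oxocyclobut-2-en-1-yl)-4H-pyran-4-one F2. O-Methylation with MeI/Ag2O (K2CO3, MeCN, rt), which should not touch the pyranone carbonyl, would lead to 9.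

Step 4. The vinylketene may be used up by intermolecular reactions, or reclose without result, if its closure onto C5 of the cross-conjugated pyranone is slow. The fallback sets out from 6 and 2 and comes back at 12. The squarate ring expansion would be moved to a simple enol ether, and ring C would be closed afterwards. 1-(Methoxymethoxy)vinyllithium (from methoxymethyl vinyl ether and t-BuLi, THF, −78 to 0 °C) would be added to 6 and the alkoxide methylated (MeOTf) to give racemic 2,3,4-trimethoxy-4-[1-(methoxymethoxy)ethenyl]cyclobut-2-en-1-one F3. Thermolysis (toluene, 110 °C) would give 2,3,4-trimethoxy-5-(methoxymethoxy)phenol F4. AcOH/BF3·OEt2 (80 °C) would acetylate the only free ring position and remove the acetal to give the symmetrical 1-(2,6-dihydroxy-3,4,5-trimethoxyphenyl)ethanone F5. Its lithium trianion (LiN(SiMe3)2, 4 equiv, THF, −78 °C) would be C-aroylated with acid chloride 2 to 1-[4-(benzyloxy)-3,5-dimethoxyphenyl]-3-(2,6-dihydroxy-3,4,5-trimethoxyphenyl)propane-1,3-dione F6. Cyclodehydration (TsOH, toluene, 90 °C), in which either of the two equivalent hydroxy groups closes ring C, would arrive at 12.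

Step 2. The methoxyenone enolate may be acylated on oxygen or twice, or condense with itself by Michael addition under the basic conditions. The fallback sets out from 2 and comes back at 4. The C3–C4 bond of the pyranone would be made in place of the C2–C3 bond. Acid chloride 2 would be converted with Me2CuLi (Et2O, −78 °C) into 1-[4-(benzyloxy)-3,5-dimethoxyphenyl]ethanone F7. Its lithium enolate (LiN(SiMe3)2, 2 equiv, THF, −78 °C) would be acylated with (E)-3-methoxyacryloyl chloride to give methoxyenedione 4, which would be cyclised with CF3CO2H as in step 2.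

**Further compounds**
F1 | step 3 | 2-[4-(benzyloxy)-3,5-dimethoxyphenyl]-6-iodo-4H-pyran-4-one | COc1cc(-c2cc(=O)cc(I)o2)cc(OC)c1OCc1ccccc1
F2 | step 3 | racemic 2-[4-(benzyloxy)-3,5-dimethoxyphenyl]-6-(1-hydroxy-2,3-dimethoxy-4-oxocyclobut-2-en-1-yl)-4H-pyran-4-one | COC1=C(OC)C(O)(c2cc(=O)cc(-c3cc(OC)c(OCc4ccccc4)c(OC)c3)o2)C1=O
F3 | step 4 | racemic 2,3,4-trimethoxy-4-[1-(methoxymethoxy)ethenyl]cyclobut-2-en-1-one | C=C(OCOC)C1(OC)C(OC)=C(OC)C1=O
F4 | step 4 | 2,3,4-trimethoxy-5-(methoxymethoxy)phenol | COCOc1cc(O)c(OC)c(OC)c1OC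
F5 | step 4 | 1-(2,6-dihydroxy-3,4,5-trimethoxyphenyl)ethanone | CC(=O)c1c(O)c(OC)c(OC)c(OC)c1O
F6 | step 4 | 1-[4-(benzyloxy)-3,5-dimethoxyphenyl]-3-(2,6-dihydroxy-3,4,5-trimethoxyphenyl)propane-1,3-dione | COc1cc(C(=O)CC(=O)c2c(O)c(OC)c(OC)c(OC)c2O)cc(OC)c1OCc1ccccc1
F7 | step 2 | 1-[4-(benzyloxy)-3,5-dimethoxyphenyl]ethanone | CC(=O)c1cc(OC)c(OCc2ccccc2)c(OC)c1
A1 | direct plan | 3,4,5-trimethoxyphenol | COc1cc(O)cc(OC)c1OC
A2 | direct plan | 1-(2-hydroxy-3,4,5,6-tetramethoxyphenyl)ethanone | CC(=O)c1c(O)c(OC)c(OC)c(OC)c1OC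
A3 | direct plan | 4-(benzyloxy)-3,5-dimethoxybenzaldehyde | COc1cc(C=O)cc(OC)c1OCc1ccccc1
A4 | direct plan | (E)-3-[4-(benzyloxy)-3,5-dimethoxyphenyl]-1-(2-hydroxy-3,4,5,6-tetramethoxyphenyl)prop-2-en-1-one | COc1cc(/C=C/C(=O)c2c(O)c(OC)c(OC)c(OC)c2OC)cc(OC)c1OCc1ccccc1
A5 | direct plan | 2-[4-(benzyloxy)-3,5-dimethoxyphenyl]-5,6,7,8-tetramethoxy-4H-chromen-4-one | COc1cc(-c2cc(=O)c3c(OC)c(OC)c(OC)c(OC)c3o2)cc(OC)c1OCc1ccccc1
A6 | direct plan | 2-(4-hydroxy-3,5-dimethoxyphenyl)-5,6,7,8-tetramethoxy-4H-chromen-4-one | COc1cc(-c2cc(=O)c3c(OC)c(OC)c(OC)c(OC)c3o2)cc(OC)c1O
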